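Follow the partner.

    starting material + partner → target (k1 = 7.1 × 10⁻⁴ M⁻¹ s⁻¹)
    second substrate + partner → second product (k2 = 0.0017 M⁻¹ s⁻¹)
    partner → decomposed reagent (k3 = 0.0031 s⁻¹)
    second substrate + protic impurity → quenched substrate (k4 = 0.0030 M⁻¹ s⁻¹)
    target ⇌ isomer of the product (K5 = 0.65, k5 = 5.5 × 10⁻⁴ s⁻¹)

starting material 1.1 M; partner 0.800 equiv; second substrate 1.00 equiv; protic impurity 0.550 M; time 8.0 h

- the state of affairs at 8.0 h: stopped, and by what, or still going (it is still moving / forward and back rates have come level / all of the starting material has reacted / the partner has run out first)
- conversion of starting material at 8.0 h
- amount of target at 8.0 h, in percent of the starting material charged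
- amount of isomer of the product at 8.0 h, in percent of the starting material charged

- the reaction counts as stopped when no species that holds the starting material changes by six tenths of a point or more over the second half of the time
- run time (flask): 8.0 h

You want to know how much of the partner reaches the starting material before it is gone. At the charges, each taker pulls on the partner at its own rate per unit of partner (a pseudo-first-order rate). The pulls add, and their sum gives the partner a lifetime of 2.90 min.

| Taker | Pull | Share of the summed pull |
|---|---|---|
| decomposition | 0.186 min⁻¹ | 0.539 |
| second substrate | 0.112 min⁻¹ | 0.325 |
| starting material | 0.0469 min⁻¹ | 0.136 |

Read it downward. At the charges, decomposition pulls half of the sum and the second substrate a third. The bottom row, its pull over the sum of the pulls at the charges, is the starting material's share of the partner.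

Each partner taken there converts one starting material, and you charged 0.800 equiv of partner, so I reckon conversion at 10.9%. The protic impurity takes second substrate faster than the partner does at the start, so the second substrate's pull on the partner fades and my figure leans low.

The run holds 166 lifetimes, so my call is: the partner has run out first. Target and isomer of the product relax with a half-life of 0.138 h, short against 8.0 h, so isomer over target goes to 0.65: target 6.58%, isomer 4.28%.

The forecast says the partner has run out first, with conversion 11.7% (10.5% to 13%), target 7.1% (6.3% to 7.9%) and isomer 4.6% (4.1% to 5.2%). Its conversion stands a little above mine. Its ground: “the starting material only gets a modest exposure to it”.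

The flask gives the partner has run out first: partner stands at 0% of its charge by 0.800 h. Conversion is 11.4%, target 6.90%, isomer 4.48%. Read back over the whole run, this flask gave the starting material 0.142 of the partner, slightly more than the 0.136 reckoned at the charges.

Now take the neighbour flask at 0.44 M of starting material, with partner and second substrate held in equivalents and the protic impurity at 0.550 M. Its two substrate pulls shrink with the charge and decomposition's does not, so the share falls to 0.0751, which reckons conversion at 6.01%. That neighbour flask gave 6.18%.

All constants are invented; the run is a simulation.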